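Readings and results are calculated from invented constants.

The proposed steps pass catalyst from form to form and destroy none of it, so free catalyst and the two catalyst intermediates together stay at the charged concentration, the loading times [starting material]. For the flask, that concentration is 0.00800 M.

| flask | starting material | second substrate | free catalyst | remark | time |
|---|---|---|---|---|---|
| ochre | 0.27 M | 1 equiv (fed, over 50 s) | 2 mol% | run made earlier |  |
| violet | 0.60 M | 1 equiv (fed, over 50 s) | 2 mol% | run made earlier |  |
| teal | 0.40 M | 1 equiv (fed, over 50 s) | 3 mol% | run made earlier |  |
| flask | 0.40 M | 1.00 equiv (fed, over 50 s) | 2 mol% |  | 3.0 h |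

| run | time / h | over-reaction product / % | target / % | starting material / % |
|---|---|---|---|---|
| ochre | 0.200 | 26 | 42 | 30 |
| ochre | 0.333 | 56 | 37 | 10 |
| ochre | 0.500 | 78 | 18 | 3 |
| ochre | 0.833 | 95 | 3 | 1 |
| ochre | 1.33 | 97 | 0 | 2 |
| ochre | 2.50 | 102 | 1 | 0 |
| violet | 0.167 | 46 | 40 | 13 |
| violet | 0.500 | 98 | 2 | 0 |
| violet | 0.833 | 102 | 0 | 0 |
| violet | 1.33 | 100 | 2 | 0 |
| violet | 2.00 | 99 | 0 | 1 |
| violet | 2.50 | 99 | 0 | 0 |
| teal | 0.200 | 68 | 26 | 6 |
| teal | 0.333 | 92 | 6 | 1 |
| teal | 0.667 | 98 | 0 | 0 |
| teal | 1.33 | 99 | 4 | 1 |
| teal | 2.50 | 98 | 0 | 0 |

(readings scatter by 1.5 percentage points)

- steps that have been proposed: starting material + free catalyst <-> catalyst intermediate A; catalyst intermediate A -> free catalyst + target; second substrate + free catalyst <-> catalyst intermediate B; catalyst intermediate B -> free catalyst + second product; free catalyst + target -> free catalyst + over-reaction product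
- the reaction counts as stopped when no species that holds the starting material changes by six tenths of a point or more over the second half of the time

- the state of affairs at 3.0 h: stopped, and by what, or still going (it is still moving / forward and back rates have come level / all of the starting material has reacted / no working catalyst is left)
- amount of over-reaction product at 3.0 h, in percent of the starting material charged

Ochre and violet carry the same loading, 2 mol%, yet at 0.500 h ochre reads 18% target and violet 2%. But a loading is a share, and the step from target to over-reaction product meets a concentration: violet holds 0.0120 M of catalyst, ochre 0.00540 M. With ochre's starting material at 3% by 0.500 h, target's loss there should be pseudo-first-order. Ochre's target falls from 18% to 3% between 0.500 h and 0.833 h, which reads as 0.277 M⁻¹ s⁻¹, the clearing constant, target's loss rate per unit of catalyst concentration. This is a rough reading, since each point carries 1.5 percentage points. With the catalyst counted as free, it gives violet a half-life of 0.0580 h, and about 5.74 of these lie between violet's 40% and 2%, so the contradiction clears.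

With its catalyst counted as free, the flask's clearing half-life comes to 0.0870 h. Ochre, with a lower catalyst concentration than the flask, was down to 3% starting material by 0.500 h, and the span from then to 3.0 h is about 28.8 of the flask's clearing half-lives. This reckoning expects starting material near 0 percent and over-reaction product near 100 percent.

The forecast reads: all of the starting material has reacted, and 99.7% over-reaction product, “with nothing still changing”. The flask gives: all of the starting material has reacted, with 100% over-reaction product at 3.0 h.

    starting material + free catalyst ⇌ catalyst intermediate A (K = 1.80 M⁻¹, k = 6.10 M⁻¹ s⁻¹)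
    catalyst intermediate A → free catalyst + target (k = 0.280 s⁻¹)
    second substrate + free catalyst ⇌ catalyst intermediate B (K = 8.40 M⁻¹, k = 3.30 M⁻¹ s⁻¹)
    catalyst intermediate B → free catalyst + second product (k = 0.520 s⁻¹)
    free catalyst + target → free catalyst + over-reaction product (k = 0.290 M⁻¹ s⁻¹)

In the flask, half of the turnover of starting material into catalyst intermediate A is done by 0.101 h, and the clearing half-life is 0.0870 h, both far shorter than 3.0 h. The final figure hides the passage through target, which stands at 7.83% at 0.0139 h, while over-reaction product has reached >99.9% by 1.50 h. For the same flask read at 8.0 h, that time is about 92.0 clearing half-lives, and the computed result is 100% over-reaction product with target at 0%.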